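## Retrosynthetic overview
1. The target is the 4,2'-hemiketal ring-chain tautomer of a (2R)-2',6'-dihydroxyflavanone. Both C–O bonds of its 2,6-dioxabicyclo[3.3.1]nonane core are cut at once, giving an achiral, unprotected 2,6,2'-trihydroxychalcone that is an isomer of the target.
2. In the forward direction, one chiral-Brønsted-acid-catalysed oxa-Michael/hemiketalisation cascade closes both rings. The catalyst sets C-2 and the geometry of the bicycle sets C-4.
3. The chalcone comes from a Claisen–Schmidt union of a pyrano-acetophenone with 2,6-dihydroxybenzaldehyde, carried as its bis-allyl ether and unmasked in the same flask.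
4. The pyrano-acetophenone comes from an o-quinone methide/oxa-6π closure with prenal on C-prenylated 2',4'-dihydroxy-6'-methoxyacetophenone.
5. Ring order: dimethylpyran, then flavanone C ring, then hemiketal ring.

Assumption: the (R)-configured phosphoric acid in step 5 is taken to give the 2R product. This is checked on the first run (ECD or X-ray), and if the sense is opposite the equally available (S)-catalyst is used with nothing else changed.

## Route

Step 1
Reactants: 1 2',4'-dihydroxy-6'-methoxyacetophenone; 2 prenyl bromide (1-bromo-3-methylbut-2-ene)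
Product: 3 2',4'-dihydroxy-6'-methoxy-3'-(3-methylbut-2-enyl)acetophenone
Conditions: 2 (1.0 equiv), KOH (2.0 equiv), H2O, 0 °C to rt, 16 h; 1 M HCl work-up; chromatography
Reagents that add atoms: prenyl bromide (2), CC(C)=CCBr
Why: Phenolate C-alkylation (biomimetic aromatic prenylation): in water the oxygens of the resorcinol dianion are hydrogen-bond solvated, so carbon takes the soft allylic bromide in an SN2 step, mainly at C-3', the site ortho to both phenolate oxygens; 5'-prenyl, diprenyl and O-prenyl by-products are removed by chromatography, and no stereocenter is formed.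

Step 2
Reactants: 3 2',4'-dihydroxy-6'-methoxy-3'-prenylacetophenone; 4 3-methylbut-2-enal (prenal)
Product: 6 1-[7-hydroxy-5-methoxy-2,2-dimethyl-8-(3-methylbut-2-enyl)-2H-chromen-6-yl]ethanone, via o-quinone methide 5 (not isolated)
Conditions: 4 (1.5 equiv), ethylenediammonium diacetate (20 mol%), PhMe, reflux, Dean–Stark, 8 h
Reagents that add atoms: prenal (4), CC(C)=CC=O
Why: Knoevenagel-type condensation/oxa-6π electrocyclisation (formal [3+3] chromene annulation): the only free ring carbon (C-5') adds to the iminium-activated enal, loss of water gives the same vinyl o-quinone methide 5 that oxidation of an o-prenylphenol gives in nature, and 5 can close only onto O-4' because the other neighbour is OMe, which forces the linear pyran; no stereocenter is formed.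

Step 3
Reactants: 7 2,6-dihydroxybenzaldehyde; 8 allyl bromide
Product: 9 2,6-bis(allyloxy)benzaldehyde
Conditions: 8 (2.4 equiv), K2CO3 (2.5 equiv), DMF, 50 °C, 6 h
Reagents that add atoms: allyl bromide (8), C=CCBr
Why: Williamson ether synthesis on both acidic phenols with an unhindered allylic bromide; allyl is chosen because it withstands KOH and leaves later under non-acidic Pd(0) conditions; no stereocenter is formed.

Step 4
Reactants: 6 chromenyl methyl ketone; 9 2,6-bis(allyloxy)benzaldehyde
Product: 11 (E)-3-(2,6-dihydroxyphenyl)-1-[7-hydroxy-5-methoxy-2,2-dimethyl-8-(3-methylbut-2-enyl)-2H-chromen-6-yl]prop-2-en-1-one, via bis-allyl chalcone 10 (not isolated)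
Conditions: KOH (15 equiv), EtOH–H2O, rt, 48 h, under argon; then Pd(PPh3)4 (5 mol%), morpholine (6 equiv), rt, 3 h; AcOH to pH 5–6 at 0 °C, in the dark; short silica column
Reagents that add atoms: none
Why: Claisen–Schmidt condensation (aldol addition, then E1cB loss of water gives the E-enone) followed by Tsuji–Trost deallylation, in which Pd(0) ionises only the two unhindered allyl aryl ethers and morpholine takes up the allyl groups while the C-prenyl group and the hindered cyclic chromene ether stay untouched; in the strongly basic medium the product is held open as its triphenolate (a vinylogous carboxylate and poor Michael acceptor), so it reaches the next step uncyclised and never meets strong acid.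

Step 5
Reactants: 11 trihydroxychalcone
Product: 13 (2R,4R)-4,2'-epoxy-4,6'-dihydroxy-5-methoxy-8-prenyl-6'',6''-dimethylpyrano[2'',3'':7,6]flavan (target CNP0170313.2), via (2R)-flavanone 12 (not isolated)
Conditions: (R)-TRIP (10 mol%), PhMe (0.05 M, reagent grade, no molecular sieves), 25–30 °C, in the dark, 48 h; recrystallisation (hexane–EtOAc) to raise ee
Reagents that add atoms: none
Why: Proposed new method: the chiral phosphoric acid bridges the enone C=O (P–OH donor) and a B-ring ortho-OH (P=O acceptor), and this proton relay turns the chalcone into a phosphate-bound vinylogous o-quinone methide whose β-carbon is attacked on one face by the A-ring 7-OH (chalcone-isomerase-like 6-endo oxa-Michael addition, sets C-2 as R); flavanone 12, whose unchelated, peri-crowded 5-OMe ketone is unusually electrophilic, is then captured by the 2'-OH, which for geometric reasons can reach only one face of C-4 (sets C-4 as R), and because the bridgehead hemiketal has no enolisable ketone and cannot dehydrate (anti-Bredt), the retro-oxa-Michael racemisation that normally limits chalcone-to-flavanone catalysis is shut off, while leaving out sieves keeps the water that reverses any parking as flavylium phosphate; the closest known reaction types are phosphoric-acid-catalysed additions to o-quinone methides generated from o-hydroxystyrenes, asymmetric Michael addition/ketalisation of 2-hydroxychalcones to 2,8-dioxabicyclo[3.3.1]nonanes, and bifunctional-catalyst oxa-Michael cyclisation of phenols onto enones.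

## Compound list
1 | 2',4'-dihydroxy-6'-methoxyacetophenone | CC(=O)c1c(O)cc(O)cc1OC | starting material
2 | prenyl bromide | CC(C)=CCBr | starting material
3 | 2',4'-dihydroxy-6'-methoxy-3'-prenylacetophenone | CC(=O)c1c(O)c(CC=C(C)C)c(O)cc1OC | intermediate
4 | 3-methylbut-2-enal (prenal) | CC(C)=CC=O | starting material
5 | vinyl o-quinone methide, exocyclic C=C with the vinyl group syn to the ring C=O (not isolated) | CC(=O)C1=C(OC)/C(=C/C=C(C)C)C(=O)C(CC=C(C)C)=C1O | intermediate
6 | 1-[7-hydroxy-5-methoxy-2,2-dimethyl-8-prenyl-2H-chromen-6-yl]ethanone | CC(=O)c1c(O)c(CC=C(C)C)c2OC(C)(C)C=Cc2c1OC | intermediate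
7 | 2,6-dihydroxybenzaldehyde | O=Cc1c(O)cccc1O | starting material
8 | allyl bromide | C=CCBr | starting material
9 | 2,6-bis(allyloxy)benzaldehyde | O=Cc1c(OCC=C)cccc1OCC=C | intermediate
10 | (E)-2,6-bis(allyloxy) chalcone of 6 (not isolated) | COc1c2C=CC(C)(C)Oc2c(CC=C(C)C)c(O)c1C(=O)/C=C/c1c(OCC=C)cccc1OCC=C | intermediate
11 | (E)-2,6,2'-trihydroxy-6'-methoxy-3'-prenyl-pyrano[4',5'] chalcone | COc1c2C=CC(C)(C)Oc2c(CC=C(C)C)c(O)c1C(=O)/C=C/c1c(O)cccc1O | intermediate
12 | (2R)-2',6'-dihydroxy-5-methoxy-8-prenyl-6'',6''-dimethylpyrano[2'',3'':7,6]flavanone (not isolated) | COc1c2c(c(CC=C(C)C)c3c1C(=O)C[C@@H](O3)c1c(O)cccc1O)OC(C)(C)C=C2 | intermediate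
13 | (2R,4R)-4,2'-hemiketal of 12, CNP0170313.2 | COc1c2c(c(CC=C(C)C)c3c1[C@@]1(O)C[C@@H](O3)c3c(O)cccc3O1)OC(C)(C)C=C2 | target

## Step count and risks
Total steps: 5. Longest linear sequence: 4 (1 → 3 → 6 → 11 → 13).

**Step 5 (greatest risk).**
- The acid may be too weak, the induction low, or the substrate may sit as flavylium phosphate.
- The fallback gives up asymmetric catalysis for resolution with recycling. It sets out from 11.
- NaOAc in EtOH at 60 °C cyclises 11 without facial control through 12 and its mirror image, the (2S)-flavanone F1.
- This gives a 1:1 mixture of 13 and the (2S,4S)-hemiketal F2.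
- Preparative chiral SFC on an amylose carbamate phase separates the two.
- F2 is reopened to 11 with KOH/MeOH (retro-oxa-Michael, then pH 5–6) and sent round again. The route is rejoined at 13.

**Step 1.**
- O-alkylation, attack at C-5' and double alkylation can make the yield of 3 poor.
- The fallback replaces direct C-alkylation by O-alkylation and a sigmatropic shift. It sets out from 1.
- Pd(PPh3)4-catalysed O-tert-prenylation of the free, non-chelated 4'-OH with methyl 2-methylbut-3-en-2-yl carbonate (THF, 0 °C to rt) gives the 4'-O-(1,1-dimethylallyl) ether F3.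
- An aromatic Claisen rearrangement (PhNEt2, 130 °C) then delivers the chain with allyl inversion as a normal prenyl group.
- The chain goes to C-3', the ortho position favoured by the bond fixation of the chelated 2'-hydroxyketone. The route is rejoined at 3.

**Step 4.**
- Both partners are di-ortho-substituted and the aldehyde is electron-rich. The equilibrium condensation may therefore stall, and the Pd stage may suffer in the crude mixture.
- The fallback uses a directed, irreversible aldol. It sets out from 6 and 9.
- LiHMDS (2.2 equiv, THF, −78 °C) makes the phenolate-enolate dianion of 6, which adds to 9 to give the racemic β-hydroxy ketone F4.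
- The doubly ortho-alkoxy benzylic alcohol of F4 is dehydrated with catalytic PPTS in PhMe at 60 °C.
- The route is rejoined at 10, which is then isolated and deallylated on its own (Pd(PPh3)4, morpholine, THF) to give 11.

## Further compounds
F1 | step 5 | (2S)-enantiomer of flavanone 12 | COc1c2c(c(CC=C(C)C)c3c1C(=O)C[C@H](O3)c1c(O)cccc1O)OC(C)(C)C=C2
F2 | step 5 | (2S,4S)-enantiomer of 13 | COc1c2c(c(CC=C(C)C)c3c1[C@]1(O)C[C@H](O3)c3c(O)cccc3O1)OC(C)(C)C=C2
F3 | step 1 | 1-[2-hydroxy-6-methoxy-4-(2-methylbut-3-en-2-yloxy)phenyl]ethanone | CC(=O)c1c(O)cc(OC(C)(C)C=C)cc1OC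
F4 | step 4 | (±)-3-[2,6-bis(allyloxy)phenyl]-3-hydroxy-1-[7-hydroxy-5-methoxy-2,2-dimethyl-8-prenyl-2H-chromen-6-yl]propan-1-one | COc1c2C=CC(C)(C)Oc2c(CC=C(C)C)c(O)c1C(=O)CC(O)c1c(OCC=C)cccc1OCC=C
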